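**Plan**

1. Locants follow spiro[5.5]undecane numbering: ring A = C1 (CMe2), C2 (CHBr), C3 (CHOH), C4 (CH2), C5 (C=CH2), C6 (spiro carbon); ring B = C7, C8 (C=O), C9 (C(OH)CH2Cl), C10, C11.
2. Retrosynthesis: ring B is taken back to its symmetric C9 ketone (C8 oxygen by desymmetrising α-oxygenation, CH2Cl by LiCH2Cl addition). The cis-bromohydrin goes back to a C2=C3 alkenyl boronate. Ring A is then cut at C3–C4 and C1–C2, which releases ethynyl pinacol boronate (C2–C3) and a ring B ketal whose quaternary carbon C6 carries an isopropenyl and a 2-(chloromethyl)vinyl group.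
3. Enabling feature: in ring A, C6 is flanked by C1(CH3)2 and by C5(=CH2)–C4H2, two three-carbon units at the isopropenyl oxidation level (one plus H, one minus a leaving group). Hydrogen-atom transfer turns one into the tertiary C1 radical, the other is a radical allyl acceptor, and the two-carbon unit is stitched in between.
4. Forward: ring B first (acetylacetone plus a C5 bis-electrophile), then two isopropenyl groups, then the radical (4+2) annulation that closes ring A, then bromoketone and bromohydrin, then desymmetrisation and oxidation of ring B.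
5. Stereochemistry: C2 and C3 come from regiospecific bromination of a boron enolate (racemic) followed by a catalyst-controlled CBS reduction run as a kinetic resolution (cis by hydride attack anti to C–Br), which caps that step at half the material. C6 and a temporary C8 carbinol come from L-proline aminoxylation of the prochiral ketone. C9 comes from chelation-controlled addition trans to the C8 oxygen.

Key step: step 5

Assumption: in 13–16 ring B is taken to prefer the chair with C1 (the CMe2 arm of ring A) equatorial and C5 axial, and the alkynyl boronate 8 is taken to accept a nucleophilic tertiary radical at its unsubstituted carbon as vinyl boronates do.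

**Route**

Step 1
Reactants: 1 1,5-dichloropentan-3-one; 2 ethane-1,2-diol
Product: 3 2,2-bis(2-chloroethyl)-1,3-dioxolane
Conditions: TsOH·H2O (cat.), toluene, reflux, Dean–Stark trap
Reagents that add atoms: none
Why: Acid-catalysed ketalisation with azeotropic removal of water masks the carbonyl that becomes C9 and gives a base-stable C5 bis-electrophile with no stereocentre.

Step 2
Reactants: 3 2,2-bis(2-chloroethyl)-1,3-dioxolane; 4 pentane-2,4-dione
Product: 5 8,8-diacetyl-1,4-dioxaspiro[4.5]decane
Conditions: K2CO3 (2.5 equiv), NaI (0.2 equiv), DMSO, 60 °C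
Reagents that add atoms: none
Why: Double C-alkylation of the acetylacetone enolate should close ring B, the second alkylation being a 6-exo-tet ring closure that is preferred over O-alkylation through an eight-membered ring, and it creates the quaternary carbon that becomes C6, which is not yet stereogenic.

Step 3
Reactants: 5 8,8-diacetyl-1,4-dioxaspiro[4.5]decane
Product: 6 8,8-di(prop-1-en-2-yl)-1,4-dioxaspiro[4.5]decane
Conditions: Ph3PCH3Br (3 equiv), KN(SiMe3)2 (2.9 equiv), THF, 0 °C to reflux
Reagents that add atoms: methyltriphenylphosphonium bromide, C[P+](c1ccccc1)(c1ccccc1)c1ccccc1.[Br-]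
Why: Twofold Wittig methylenation with a non-nucleophilic base should avoid retro-Claisen cleavage of the non-enolisable 1,3-diketone and gives two homotopic isopropenyl groups on the future C6.

Step 4
Reactants: 6 8,8-di(prop-1-en-2-yl)-1,4-dioxaspiro[4.5]decane
Product: 7 8-(3-chloroprop-1-en-2-yl)-8-(prop-1-en-2-yl)-1,4-dioxaspiro[4.5]decane
Conditions: NaOCl (aq., 1.0 equiv), CeCl3·7H2O (1.0 equiv), CH2Cl2/H2O, 0 °C
Reagents that add atoms: sodium hypochlorite, [Na+].[O-]Cl
Why: Ene-type allylic chlorination by hypochlorous acid (chlorine to the CH2 terminus, loss of a methyl proton) should turn one isopropenyl group into a 2-(chloromethyl)vinyl group; the two groups are homotopic, so no isomers arise, and unreacted 6 is recovered and recycled while the dichloride is removed.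

Step 5
Reactants: 7 8-(3-chloroprop-1-en-2-yl)-8-(prop-1-en-2-yl)-1,4-dioxaspiro[4.5]decane; 8 2-ethynyl-4,4,5,5-tetramethyl-1,3,2-dioxaborolane
Product: 9 2-[9,9-(ethylenedioxy)-1,1-dimethyl-5-methylidenespiro[5.5]undec-2-en-3-yl]-4,4,5,5-tetramethyl-1,3,2-dioxaborolane
Conditions: Fe(acac)3 (30 mol %), PhSiH3 (2 equiv, slow addition), Na2HPO4 (2 equiv), 8 (5 equiv), degassed THF/i-PrOH 4:1, 40 °C
Reagents that add atoms: none
Why: Proposed new method: an iron hydride formed from Fe(acac)3 and PhSiH3 should transfer a hydrogen atom to the CH2 terminus of the isopropenyl group of 7, the resulting tertiary radical at the future C1 adds to the unsubstituted carbon of 8 (bond C1–C2), and the α-boryl vinyl radical at C3 attacks the CH2 terminus of the 2-(chloromethyl)vinyl group (bond C3–C4), after which the β-chloro tertiary radical expels chloride (directly or after reduction by divalent iron) to leave the exocyclic methylene and return iron to the trivalent state. The closest known reaction types are the iron-hydride (MHAT) reductive coupling of unactivated alkenes with radical acceptors and radical allylation of allyl halides or sulfones by addition–fragmentation (SH2'); their merger with an alkynyl boronate as two-carbon acceptor in a ring-forming cascade has not been described. Ring A closes by 6-endo-trig attack of the vinyl radical on a 1,1-disubstituted alkene, which should beat 5-exo closure because the internal alkene carbon is fully substituted and sits next to the quaternary C6. No stereocentre is formed, since ring B is symmetric and C3 is sp2, so 9 is achiral. The step needs chemoselective hydrogen-atom transfer (the isopropenyl group is more electron-rich than the chloromethyl-substituted alkene, and transfer to the latter only expels chloride and regenerates 6), intermolecular trapping of the C1 radical faster than its 1,2-vinyl shift (a large excess of 8 is used for this), and fixed positions of boron and of the new alkenes, which follow from the site of radical addition and from the C–Cl fragmentation.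

Step 6
Reactants: 9 2-[9,9-(ethylenedioxy)-1,1-dimethyl-5-methylidenespiro[5.5]undec-2-en-3-yl]-4,4,5,5-tetramethyl-1,3,2-dioxaborolane
Product: 11 rac-2-bromo-9,9-(ethylenedioxy)-1,1-dimethyl-5-methylidenespiro[5.5]undecan-3-one, via enol borate 10 (not isolated)
Conditions: Me3NO (anhydrous, 1.1 equiv), THF, 60 °C; then NBS (1.05 equiv), −78 °C; aq. NaHCO3 work-up; used at once
Reagents that add atoms: trimethylamine N-oxide, C[N+](C)(C)[O-]; N-bromosuccinimide, O=C1CCC(=O)N1Br
Why: Amine-oxide oxidation of the alkenyl boronic ester (1,2-shift of the alkenyl group from boron to oxygen) keeps the double bond between C2 and C3 and so should give the boron enolate regiospecifically, which NBS brominates at C2 and not at the more acidic C4; C2 forms as a racemate because ring B is symmetric and nothing controls the face.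

Step 7
Reactants: 11 rac-2-bromo-9,9-(ethylenedioxy)-1,1-dimethyl-5-methylidenespiro[5.5]undecan-3-one
Product: 13 (2R,3S)-2-bromo-3-hydroxy-1,1-dimethyl-5-methylidenespiro[5.5]undecan-9-one, via bromohydrin ketal 12 (not isolated)
Conditions: (R)-2-methyl-CBS-oxazaborolidine (0.3 equiv), catecholborane (0.6 equiv), toluene, −78 °C, partial conversion; MeOH; then 1 M HCl, acetone, 0 °C to rt; chromatography
Reagents that add atoms: none
Why: The CBS (Corey–Bakshi–Shibata) reduction is used as a kinetic resolution in which the (2R)-bromoketone is the matched enantiomer, because catalyst-directed hydride delivery (bromine-bearing side as the large group) and the inherent attack of hydride anti to the C–Br bond both give the (3S) alcohol cis to bromine, while the (2S)-ketone should react slowly and is removed after the acid treatment that also cleaves the dioxolane.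

Step 8
Reactants: 13 (2R,3S)-2-bromo-3-hydroxy-1,1-dimethyl-5-methylidenespiro[5.5]undecan-9-one
Product: 15 (2R,3S,6R,8R)-2-bromo-3,8-dihydroxy-1,1-dimethyl-5-methylidenespiro[5.5]undecan-9-one, via aminooxy ketone 14 (not isolated)
Conditions: L-proline (0.3 equiv), PhNO (1.2 equiv, slow addition), DMSO, rt; then CuSO4·5H2O (0.3 equiv), MeOH, 0 °C
Reagents that add atoms: nitrosobenzene, O=Nc1ccccc1
Why: Proline-catalysed α-aminoxylation (enamine catalysis) followed by N–O cleavage should set C8 as (R) as it does for cyclohexanone, and of the two diastereotopic α-methylene groups the one is oxidised whose C–O bond forms on the face away from the axial C5 arm (equatorial, cis to the C1 arm), which makes C6 a stereocentre of (R) configuration.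

Step 9
Reactants: 15 (2R,3S,6R,8R)-2-bromo-3,8-dihydroxy-1,1-dimethyl-5-methylidenespiro[5.5]undecan-9-one
Product: 16 (2R,3S,6R,8R,9S)-2-bromo-9-(chloromethyl)-1,1-dimethyl-5-methylidenespiro[5.5]undecane-3,8,9-triol
Conditions: LiN(SiMe3)2 (2.1 equiv), THF, −78 °C; ICH2Cl (3 equiv), MeLi·LiBr (3 equiv), −78 °C; AcOH, −78 °C
Reagents that add atoms: chloroiodomethane, ClCI
Why: (Chloromethyl)lithium made in situ by iodine–lithium exchange should add to the C9 ketone under Cram-chelate control by the lithium alkoxide at C8, entering from the face of the C8–H bond (equatorial attack), which sets C9 as (S) with its hydroxyl cis to the C8 oxygen; the cold acid quench prevents closure of the chlorohydrin to an epoxide.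

Step 10
Reactants: 16 (2R,3S,6R,8R,9S)-2-bromo-9-(chloromethyl)-1,1-dimethyl-5-methylidenespiro[5.5]undecane-3,8,9-triol
Product: 17 (2R,3S,6R,9S)-2-bromo-9-(chloromethyl)-3,9-dihydroxy-1,1-dimethyl-5-methylidenespiro[5.5]undecan-8-one
Conditions: [(neocuproine)Pd(OAc)]2(OTf)2 (5 mol %), 1,4-benzoquinone (1.5 equiv), MeCN/H2O 10:1, rt
Reagents that add atoms: none
Why: Chelation-directed oxidation of vicinal diols by the cationic divalent palladium catalyst should convert only the secondary C8 hydroxyl next to the tertiary C9 hydroxyl into the ketone and leave the isolated C3 hydroxyl, the halides and the alkene untouched; no stereocentre is formed and the temporary C8 centre is removed.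

**Compound list**

1 | 1,5-dichloropentan-3-one | ClCCC(=O)CCCl | starting material
2 | ethane-1,2-diol | OCCO | starting material
3 | 2,2-bis(2-chloroethyl)-1,3-dioxolane | ClCCC1(CCCl)OCCO1 | intermediate
4 | pentane-2,4-dione | CC(=O)CC(C)=O | starting material
5 | 8,8-diacetyl-1,4-dioxaspiro[4.5]decane | CC(=O)C1(CCC2(CC1)OCCO2)C(C)=O | intermediate
6 | 8,8-di(prop-1-en-2-yl)-1,4-dioxaspiro[4.5]decane | CC(=C)C1(CCC2(CC1)OCCO2)C(C)=C | intermediate
7 | 8-(3-chloroprop-1-en-2-yl)-8-(prop-1-en-2-yl)-1,4-dioxaspiro[4.5]decane | CC(=C)C1(CCC2(CC1)OCCO2)C(=C)CCl | intermediate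
8 | 2-ethynyl-4,4,5,5-tetramethyl-1,3,2-dioxaborolane | C#CB1OC(C)(C)C(C)(C)O1 | starting material
9 | 2-[9,9-(ethylenedioxy)-1,1-dimethyl-5-methylidenespiro[5.5]undec-2-en-3-yl]-4,4,5,5-tetramethyl-1,3,2-dioxaborolane | C=C1CC(B2OC(C)(C)C(C)(C)O2)=CC(C)(C)C13CCC4(CC3)OCCO4 | intermediate
10 | 2-{[9,9-(ethylenedioxy)-1,1-dimethyl-5-methylidenespiro[5.5]undec-2-en-3-yl]oxy}-4,4,5,5-tetramethyl-1,3,2-dioxaborolane (enol borate) | C=C1CC(OB2OC(C)(C)C(C)(C)O2)=CC(C)(C)C13CCC4(CC3)OCCO4 | intermediate
11 | rac-2-bromo-9,9-(ethylenedioxy)-1,1-dimethyl-5-methylidenespiro[5.5]undecan-3-one (racemate) | C=C1CC(=O)C(Br)C(C)(C)C12CCC3(CC2)OCCO3 | intermediate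
12 | (2R,3S)-2-bromo-9,9-(ethylenedioxy)-1,1-dimethyl-5-methylidenespiro[5.5]undecan-3-ol | C=C1C[C@H](O)[C@H](Br)C(C)(C)C12CCC3(CC2)OCCO3 | intermediate
13 | (2R,3S)-2-bromo-3-hydroxy-1,1-dimethyl-5-methylidenespiro[5.5]undecan-9-one | C=C1C[C@H](O)[C@H](Br)C(C)(C)C12CCC(=O)CC2 | intermediate
14 | (2R,3S,6R,8R)-8-(anilinooxy)-2-bromo-3-hydroxy-1,1-dimethyl-5-methylidenespiro[5.5]undecan-9-one | C=C1C[C@H](O)[C@H](Br)C(C)(C)[C@@]12CCC(=O)[C@H](ONc3ccccc3)C2 | intermediate
15 | (2R,3S,6R,8R)-2-bromo-3,8-dihydroxy-1,1-dimethyl-5-methylidenespiro[5.5]undecan-9-one | C=C1C[C@H](O)[C@H](Br)C(C)(C)[C@@]12CCC(=O)[C@H](O)C2 | intermediate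
16 | (2R,3S,6R,8R,9S)-2-bromo-9-(chloromethyl)-1,1-dimethyl-5-methylidenespiro[5.5]undecane-3,8,9-triol | C=C1C[C@H](O)[C@H](Br)C(C)(C)[C@@]12CC[C@@](O)(CCl)[C@H](O)C2 | intermediate
17 | (2R,3S,6R,9S)-2-bromo-9-(chloromethyl)-3,9-dihydroxy-1,1-dimethyl-5-methylidenespiro[5.5]undecan-8-one | C=C1C[C@H](O)[C@H](Br)C(C)(C)[C@@]12CC[C@@](O)(CCl)C(=O)C2 | target

**Count and risks**

Total steps: 10. Longest linear sequence: 10 steps (1 to 17; 2, 4 and 8 enter along the way).

Steps most likely to fail:

1. Step 5 (Proposed new method). The bimolecular addition of the hindered C1 radical to the alkyne may be outrun by its 1,2-vinyl shift through 3-exo closure onto the neighbouring alkene. The vinyl radical may abstract hydrogen from ring B instead of cyclising. The alkynyl C–B bond may be cleaved in the protic medium. The fallback sets out from 3 and comes back at 11; it builds ring A first by the classical Michael–Claisen annulation, which forms the same two bonds by known chemistry, and then attaches ring B with 3. Mesityl oxide and dimethyl malonate (NaOMe, MeOH, reflux) give methyl 2,2-dimethyl-4,6-dioxocyclohexane-1-carboxylate F1, which aqueous KOH and then hot HCl convert into 5,5-dimethylcyclohexane-1,3-dione F2. Isobutanol with TsOH gives 3-isobutoxy-5,5-dimethylcyclohex-2-en-1-one F3. NaI in acetone turns 3 into 2,2-bis(2-iodoethyl)-1,3-dioxolane F4, and two successive alkylations of F3 at C6 with F4 (LiN(i-Pr)2, THF, −78 °C to rt) give 9,9-(ethylenedioxy)-3-isobutoxy-1,1-dimethylspiro[5.5]undec-3-en-5-one F5. Deprotonation at the only remaining acidic methylene (C2) with LiN(i-Pr)2 and bromination with NBS give 2-bromo-9,9-(ethylenedioxy)-3-isobutoxy-1,1-dimethylspiro[5.5]undec-3-en-5-one F6. Me3SiCH2Li with CeCl3 adds to the carbonyl to give 2-bromo-9,9-(ethylenedioxy)-3-isobutoxy-1,1-dimethyl-5-[(trimethylsilyl)methyl]spiro[5.5]undec-3-en-5-ol F7, and aqueous oxalic acid then brings about Peterson elimination and enol ether hydrolysis without opening the dioxolane, which gives 11.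

2. Step 8. The catalyst may discriminate poorly between the two diastereotopic α-methylene groups, so that control at C6 is lost, or the nitroso compound may react with the exocyclic alkene in an ene reaction. The fallback sets out from 13 and comes back at 15. Silylation (t-BuMe2SiOTf, 2,6-lutidine) gives (2R,3S)-2-bromo-3-(tert-butyldimethylsilyloxy)-1,1-dimethyl-5-methylidenespiro[5.5]undecan-9-one F8. Deprotonation with C2-symmetric lithium bis(1-phenylethyl)amide (whichever enantiomer removes the C8 proton) and LiCl in the presence of Me3SiCl gives the silyl enol ether (2R,3S,6R)-2-bromo-3-(tert-butyldimethylsilyloxy)-1,1-dimethyl-5-methylidene-9-(trimethylsilyloxy)spiro[5.5]undec-8-ene F9. Rubottom oxidation with dimethyldioxirane from the face away from the axial C5 arm, with mild acid work-up, gives (2R,3S,6R,8R)-2-bromo-3-(tert-butyldimethylsilyloxy)-8-hydroxy-1,1-dimethyl-5-methylidenespiro[5.5]undecan-9-one F10, and HF·pyridine removes the silyl ether to give 15.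

3. Step 9. The hydroxy ketone may enolise and undergo an α-ketol shift under the strongly basic conditions, or the nucleophile may enter axially and give the C9 epimer. The fallback sets out from 15 and comes back at 16. Both hydroxyl groups are silylated (Et3SiOTf, 2,6-lutidine) to (2R,3S,6R,8R)-2-bromo-1,1-dimethyl-5-methylidene-3,8-bis(triethylsilyloxy)spiro[5.5]undecan-9-one F11. Corey–Chaykovsky epoxidation with dimethylsulfoxonium methylide (Me3S(O)I, NaH, DMSO), which attacks cyclohexanones equatorially, should give the spiro-epoxide F12 with the C–O bond axial. LiCl with AcOH in THF opens the epoxide at its CH2 terminus to (2R,3S,6R,8R,9S)-2-bromo-9-(chloromethyl)-1,1-dimethyl-5-methylidene-3,8-bis(triethylsilyloxy)spiro[5.5]undecan-9-ol F13, and HF·pyridine removes both silyl ethers to give 16.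

**Further compounds**

F1 | step 5 | methyl 2,2-dimethyl-4,6-dioxocyclohexane-1-carboxylate | COC(=O)C1C(=O)CC(=O)CC1(C)C
F2 | step 5 | 5,5-dimethylcyclohexane-1,3-dione | CC1(C)CC(=O)CC(=O)C1
F3 | step 5 | 3-isobutoxy-5,5-dimethylcyclohex-2-en-1-one | CC(C)COC1=CC(=O)CC(C)(C)C1
F4 | step 5 | 2,2-bis(2-iodoethyl)-1,3-dioxolane | ICCC1(CCI)OCCO1
F5 | step 5 | 9,9-(ethylenedioxy)-3-isobutoxy-1,1-dimethylspiro[5.5]undec-3-en-5-one | CC(C)COC1=CC(=O)C2(CCC3(CC2)OCCO3)C(C)(C)C1
F6 | step 5 | 2-bromo-9,9-(ethylenedioxy)-3-isobutoxy-1,1-dimethylspiro[5.5]undec-3-en-5-one (racemate) | CC(C)COC1=CC(=O)C2(CCC3(CC2)OCCO3)C(C)(C)C1Br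
F7 | step 5 | 2-bromo-9,9-(ethylenedioxy)-3-isobutoxy-1,1-dimethyl-5-[(trimethylsilyl)methyl]spiro[5.5]undec-3-en-5-ol (racemic) | CC(C)COC1=CC(O)(C[Si](C)(C)C)C2(CCC3(CC2)OCCO3)C(C)(C)C1Br
F8 | step 8 | (2R,3S)-2-bromo-3-(tert-butyldimethylsilyloxy)-1,1-dimethyl-5-methylidenespiro[5.5]undecan-9-one | C=C1C[C@H](O[Si](C)(C)C(C)(C)C)[C@H](Br)C(C)(C)C12CCC(=O)CC2
F9 | step 8 | (2R,3S,6R)-2-bromo-3-(tert-butyldimethylsilyloxy)-1,1-dimethyl-5-methylidene-9-(trimethylsilyloxy)spiro[5.5]undec-8-ene | C=C1C[C@H](O[Si](C)(C)C(C)(C)C)[C@H](Br)C(C)(C)[C@@]12CCC(O[Si](C)(C)C)=CC2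
F10 | step 8 | (2R,3S,6R,8R)-2-bromo-3-(tert-butyldimethylsilyloxy)-8-hydroxy-1,1-dimethyl-5-methylidenespiro[5.5]undecan-9-one | C=C1C[C@H](O[Si](C)(C)C(C)(C)C)[C@H](Br)C(C)(C)[C@@]12CCC(=O)[C@H](O)C2
F11 | step 9 | (2R,3S,6R,8R)-2-bromo-1,1-dimethyl-5-methylidene-3,8-bis(triethylsilyloxy)spiro[5.5]undecan-9-one | C=C1C[C@H](O[Si](CC)(CC)CC)[C@H](Br)C(C)(C)[C@@]12CCC(=O)[C@H](O[Si](CC)(CC)CC)C2
F12 | step 9 | spiro-epoxide of F11 at C9 (oxirane oxygen axial, cis to the C8 oxygen) | C=C1C[C@H](O[Si](CC)(CC)CC)[C@H](Br)C(C)(C)[C@@]12CC[C@@]3(CO3)[C@H](O[Si](CC)(CC)CC)C2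
F13 | step 9 | (2R,3S,6R,8R,9S)-2-bromo-9-(chloromethyl)-1,1-dimethyl-5-methylidene-3,8-bis(triethylsilyloxy)spiro[5.5]undecan-9-ol | C=C1C[C@H](O[Si](CC)(CC)CC)[C@H](Br)C(C)(C)[C@@]12CC[C@@](O)(CCl)[C@H](O[Si](CC)(CC)CC)C2
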